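The eleven-membered carbocycle (C1–C11; C1 bears the exocyclic methylene, C5 the carboxyl) holds two carbinol carbons, C7 and C11, of the same spatial sense on either side of C8–C9–C10, and C9 (CMe2) can be carried as C=CH2. This latent C2-symmetric 2-methylenepropane-1,3-diyl unit is disconnected at C7–C8 and C10–C11. In one operation a linchpin carrying a diisopinocampheylboryl group at each allylic terminus (Ipc from (+)-α-pinene, made and used in solution) adds to methyl 4-oxobutanoate and then to 3-(trimethylsilyl)propynal. Both bonds and both stereocentres form, giving an acyclic anti-1,5-diol; no ring closes. The ring is closed later at C4=C5.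

Key step: step 2

Remarks on the chemistry (assumptions)
- Numbering: C1 is the ring carbon bearing the exocyclic CH2; then C2, C3, C4=C5 (C5 bears CO2H), C6, C7 (O-angelate), C8, C9 (CMe2), C10, C11 (OH). The target is (7S,11S) with an (E)-C4=C5 bond (C3 and C6 cis on the alkene) and a (Z)-2-methylbut-2-enoate.
- The two carbinols keep one spatial sense throughout; only their CIP labels change with the neighbours (for example 4R,8S in diol 9).
- (−)-B-Chlorodiisopinocampheylborane 2, the commercial reagent derived from (+)-α-pinene, is taken as a starting material. It is the antipode expected to add to the Si face of both aldehydes.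
- The linchpin is made from dilithiated 2-methylpropene rather than from a 1,3-dihalide and magnesium, since a 2-(halomethyl)allyl metal species is prone to 1,3-elimination to methylenecyclopropane and to Wurtz coupling. Each of the two allylic termini takes up one molecule of 2, so step 1 consumes two equivalents of 2.

Step 1
Reactants: 1 2-methylpropene; 2 (−)-B-chlorodiisopinocampheylborane (two equivalents, one per allylic terminus, both incorporated)
Product: 4 2-methylenepropane-1,3-diylbis(diisopinocampheylborane), via 2-methylenepropane-1,3-diyldilithium 3 (not isolated)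
Conditions: n-BuLi (2.1 equiv), TMEDA (2.1 equiv), hexane, 0 °C → rt, precipitated dilithium salt washed in the flask with hexane; then 2 (2.0 equiv), Et2O, −78 → 0 °C; LiCl allowed to settle, supernatant used directly
Reagents that add atoms: (−)-B-chlorodiisopinocampheylborane (the second equivalent of 2), ClB([C@H]1[C@H](C)[C@H]2C[C@@H](C1)C2(C)C)[C@H]1[C@H](C)[C@H]2C[C@@H](C1)C2(C)C
Why: double allylic metalation of 2-methylpropene gives the cross-conjugated dianion, and salt metathesis of each of its two C–Li termini with the B–Cl bond of one molecule of 2 should give the bis(allylborane), the twofold analogue of the standard preparation of B-allyldiisopinocampheylborane.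

Step 2
Reactants: 4 2-methylenepropane-1,3-diylbis(diisopinocampheylborane); 5 methyl 4-oxobutanoate; 6 3-(trimethylsilyl)prop-2-ynal
Product: 9 methyl (4R,8S)-4,8-dihydroxy-6-methylidene-10-(trimethylsilyl)dec-9-ynoate, via mono-adduct allylborane 7 (not isolated), via bis-borinate 8 (not isolated)
Conditions: 4 (ca. 1.3 equiv), Et2O, −78 °C; 5 (1.0 equiv) added slowly as a dilute solution, 2 h; then 6 (2.5 equiv), −78 °C, 3 h; MeOH quench; NaBO3·4H2O, THF/H2O, rt
Reagents that add atoms: none
Why: Proposed new method: each C–C bond should form by allylboration through a closed six-membered chair (Zimmerman–Traxler-type) transition state with the aldehyde substituent equatorial, boron passing to oxygen and the allyl unit being transposed, so that the first addition (C7–C8) leaves a new allylborane 7 that then adds to the ynal (C10–C11). The closest known reaction type is the allylboration of aldehydes with B-allyldiisopinocampheylboranes, including the bidirectional use of this linchpin with one aldehyde taken twice; what is new is the ordered use of two different aldehydes, and no ring is closed. C7 and C11 are both set by the isopinocampheyl groups on boron (reagent control, Si-face attack on each aldehyde), which gives the same spatial sense at both carbinols, formally (4R,8S) because the alkynyl group outranks C10. The step needs cross-selectivity, one molecule of each aldehyde per linchpin, and three features should secure it: the intact linchpin should be the better nucleophile because its second C–B bond donates into the allyl π system and is lost as a donor after the first addition, the less electrophilic aliphatic aldehyde 5 is the limiting component dosed slowly into an excess of 4 at −78 °C, and the fast ynal 6 is then used in excess to consume every remaining allylborane. The symmetric by-products (double adducts of 5 or of 6) differ from 9 in the number of ester groups and should separate after step 3 as a bis-lactone and a diol. Double stereodifferentiation should also raise the enantiomeric purity of the anti diol, since a facial error at either carbinol gives a separable syn diastereomer.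

Step 3
Reactants: 9 methyl (4R,8S)-4,8-dihydroxy-6-methylidene-10-(trimethylsilyl)dec-9-ynoate
Product: 10 (5R)-5-[(4S)-4-hydroxy-2-methylidene-6-(trimethylsilyl)hex-5-yn-1-yl]oxolan-2-one
Conditions: PPTS (cat.), CH2Cl2, rt
Reagents that add atoms: none
Why: acid-catalysed intramolecular transesterification (γ-lactonisation) engages only C7–OH, since C11–OH could only give a nine-membered ring, and thereby differentiates the two carbinols without touching either stereocentre.

Step 4
Reactants: 10 (5R)-5-[(4S)-4-hydroxy-2-methylidene-6-(trimethylsilyl)hex-5-yn-1-yl]oxolan-2-one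
Product: 11 (5R)-5-{(4S)-4-[(tert-butyldimethylsilyl)oxy]-2-methylidene-6-(trimethylsilyl)hex-5-yn-1-yl}oxolan-2-one
Conditions: TBSCl, imidazole, DMF, rt
Reagents that add atoms: tert-butyldimethylsilyl chloride, CC(C)(C)[Si](C)(C)Cl
Why: standard silylation of the only free hydroxyl (C11) gives an ether that should survive the amide base, aqueous base and mild acid used later.

Step 5
Reactants: 11 (5R)-5-{(4S)-4-[(tert-butyldimethylsilyl)oxy]-2-methylidene-6-(trimethylsilyl)hex-5-yn-1-yl}oxolan-2-one
Product: 13 (5R)-5-{(4S)-4-[(tert-butyldimethylsilyl)oxy]-2,2-dimethyl-6-(trimethylsilyl)hex-5-yn-1-yl}oxolan-2-one, via N′-alkyl sulfonylhydrazide 12 (not isolated)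
Conditions: aq. CH2O, n-C8H17SO2NHNH2, Fe(acac)3 (cat.), PhSiH3, THF/MeOH, rt; then MeOH, 60 °C
Reagents that add atoms: formaldehyde, C=O (delivered as its N-octylsulfonylhydrazone)
Why: metal-hydride hydrogen-atom transfer (Mukaiyama-type) to the 1,1-disubstituted C9=CH2, the only alkene present, gives the tertiary C9 radical, which adds to the hydrazone carbon, and thermal loss of sulfinate and dinitrogen from the alkylated hydrazide leaves the second methyl group, so C9 becomes the achiral CMe2 carbon while the silyl-capped alkyne, lactone and silyl ether should stay inert.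

Step 6
Reactants: 13 (5R)-5-{(4S)-4-[(tert-butyldimethylsilyl)oxy]-2,2-dimethyl-6-(trimethylsilyl)hex-5-yn-1-yl}oxolan-2-one
Product: 14 (5R)-5-{(4S)-4-[(tert-butyldimethylsilyl)oxy]-2,2-dimethylhex-5-yn-1-yl}oxolan-2-one
Conditions: K2CO3 (cat.), MeOH, 0 °C; aq. NH4Cl
Reagents that add atoms: none
Why: methanolysis of the C(sp)–Si bond is far faster than cleavage of the secondary silyl ether, and any ring-opened hydroxy ester should reclose on work-up because the γ-lactone is the thermodynamic form.

Step 7
Reactants: 14 (5R)-5-{(4S)-4-[(tert-butyldimethylsilyl)oxy]-2,2-dimethylhex-5-yn-1-yl}oxolan-2-one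
Product: 16 (5R)-5-{(4S)-4-[(tert-butyldimethylsilyl)oxy]-5-iodo-2,2-dimethylhex-5-en-1-yl}oxolan-2-one, via iodoalkenylborane 15 (not isolated)
Conditions: B-I-9-BBN, pentane/CH2Cl2, −20 °C; then AcOH, 0 °C; aq. NaHCO3
Reagents that add atoms: B-iodo-9-borabicyclo[3.3.1]nonane, IB1C2CCCC1CCC2
Why: syn iodoboration of the terminal alkyne places iodine on the internal carbon C1 and boron on the terminal carbon (Markovnikov haloboration), and protonolysis of the alkenyl C–B bond with acetic acid should give the 2-iodo-1-alkene.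

Step 8
Reactants: 16 (5R)-5-{(4S)-4-[(tert-butyldimethylsilyl)oxy]-5-iodo-2,2-dimethylhex-5-en-1-yl}oxolan-2-one; 17 3,3-diethoxyprop-1-ene (acrolein diethyl acetal)
Product: 19 (5R)-5-{(4S)-4-[(tert-butyldimethylsilyl)oxy]-8,8-diethoxy-2,2-dimethyl-5-methylideneoctyl}oxolan-2-one, via B-(3,3-diethoxypropyl)-9-BBN 18 (not isolated)
Conditions: 17, 9-BBN-H, THF, 0 °C → rt; then 16, PdCl2(dppf) (cat.), AsPh3, Cs2CO3, DMF/THF/H2O, rt
Reagents that add atoms: none
Why: anti-Markovnikov hydroboration gives the primary alkylborane, and B-alkyl Suzuki–Miyaura coupling with the alkenyl iodide should form C1–C2, leaving the exocyclic methylene in place and bringing C2–C4 with C4 masked as an acetal.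

Step 9
Reactants: 19 (5R)-5-{(4S)-4-[(tert-butyldimethylsilyl)oxy]-8,8-diethoxy-2,2-dimethyl-5-methylideneoctyl}oxolan-2-one
Product: 21 diethyl [(5S)-5-{(4S)-4-[(tert-butyldimethylsilyl)oxy]-8,8-diethoxy-2,2-dimethyl-5-methylideneoctyl}-2-oxooxolan-3-yl]phosphonate (epimers at the phosphonate carbon), via enol phosphate 20 (not isolated)
Conditions: LiN(iPr)2 (1.1 equiv), THF, −78 °C; ClP(O)(OEt)2; then LiN(iPr)2 (2.2 equiv), −78 °C → rt; AcOH
Reagents that add atoms: diethyl chlorophosphate, CCOP(=O)(Cl)OCC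
Why: O-phosphorylation of the lactone enolate followed by base-induced 1,3-migration of phosphorus from oxygen to carbon (the vinyl phosphate to β-carbonyl phosphonate rearrangement known for lactones) should install the phosphonate at C5, whose configuration is irrelevant because C5 becomes sp2.

Step 10
Reactants: 21 diethyl [(5S)-5-{(4S)-4-[(tert-butyldimethylsilyl)oxy]-8,8-diethoxy-2,2-dimethyl-5-methylideneoctyl}-2-oxooxolan-3-yl]phosphonate
Product: 22 diethyl [(5S)-5-{(4S)-4-[(tert-butyldimethylsilyl)oxy]-2,2-dimethyl-5-methylidene-8-oxooctyl}-2-oxooxolan-3-yl]phosphonate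
Conditions: PPTS (cat.), acetone/H2O, 40 °C
Reagents that add atoms: water, O
Why: mild acid-catalysed hydrolysis of the acyclic diethyl acetal should free the C4 aldehyde under conditions that a hindered secondary silyl ether and the lactone tolerate.

Step 11
Reactants: 22 diethyl [(5S)-5-{(4S)-4-[(tert-butyldimethylsilyl)oxy]-2,2-dimethyl-5-methylidene-8-oxooctyl}-2-oxooxolan-3-yl]phosphonate
Product: 23 (1E,6S,10S)-6-[(tert-butyldimethylsilyl)oxy]-8,8-dimethyl-5-methylidene-11-oxabicyclo[8.2.1]tridec-1-en-12-one (eleven-membered carbocycle C1–C11 bridged by the C5-carbonyl/C7–O lactone)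
Conditions: LiCl, DBU, MeCN, rt, slow addition to high dilution (ca. 1 mM)
Reagents that add atoms: none
Why: intramolecular Horner–Wadsworth–Emmons olefination under Masamune–Roush conditions should close the eleven-membered ring at C4=C5, the stabilised phosphonate favouring the (E)-alkylidene lactone (C3 anti to the carbonyl, C3 and C6 cis on the alkene), which is the geometry of the target and the one the bridged bicycle accommodates.

Step 12
Reactants: 23 (1E,6S,10S)-6-[(tert-butyldimethylsilyl)oxy]-8,8-dimethyl-5-methylidene-11-oxabicyclo[8.2.1]tridec-1-en-12-one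
Product: 25 prop-2-en-1-yl (1E,6S,10S)-6-[(tert-butyldimethylsilyl)oxy]-10-hydroxy-8,8-dimethyl-5-methylidenecycloundec-1-ene-1-carboxylate, via potassium carboxylate 24 (not isolated)
Conditions: KOH (1.2 equiv), THF/H2O, rt; evaporation to dryness; allyl bromide, DMF, 0 °C → rt; neutral work-up, used at once
Reagents that add atoms: potassium hydroxide, [K+].[OH-]; allyl bromide, C=CCBr
Why: saponification cleaves the lactone at the acyl–oxygen bond (C7 retained) and the carboxylate is O-alkylated (SN2) without ever being protonated, so the γ-hydroxy acid has no chance to relactonise and C7–OH is left as the only free hydroxyl.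

Step 13
Reactants: 25 prop-2-en-1-yl (1E,6S,10S)-6-[(tert-butyldimethylsilyl)oxy]-10-hydroxy-8,8-dimethyl-5-methylidenecycloundec-1-ene-1-carboxylate; 26 angelic acid [(2Z)-2-methylbut-2-enoic acid]
Product: 28 prop-2-en-1-yl (1E,6S,10S)-6-[(tert-butyldimethylsilyl)oxy]-8,8-dimethyl-10-{[(2Z)-2-methylbut-2-enoyl]oxy}-5-methylidenecycloundec-1-ene-1-carboxylate, via angelic 2,4,6-trichlorobenzoic anhydride 27 (not isolated)
Conditions: 26, 2,4,6-Cl3C6H2COCl, Et3N, toluene, rt; then 25, toluene, 70 °C
Reagents that add atoms: none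
Why: Yamaguchi-type esterification through the preformed mixed anhydride acylates C7–OH without a nucleophilic catalyst, which should keep the (Z)-2-methylbut-2-enoyl group from isomerising to the tiglate, while the conjugated, α-branched allyl ester is a poor acceptor for relactonisation; C7 is untouched.

Step 14
Reactants: 28 prop-2-en-1-yl (1E,6S,10S)-6-[(tert-butyldimethylsilyl)oxy]-8,8-dimethyl-10-{[(2Z)-2-methylbut-2-enoyl]oxy}-5-methylidenecycloundec-1-ene-1-carboxylate
Product: 29 (1E,6S,10S)-6-[(tert-butyldimethylsilyl)oxy]-8,8-dimethyl-10-{[(2Z)-2-methylbut-2-enoyl]oxy}-5-methylidenecycloundec-1-ene-1-carboxylic acid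
Conditions: Pd(PPh3)4 (cat.), morpholine, THF, rt
Reagents that add atoms: none
Why: Tsuji–Trost-type deallylation, in which the zerovalent palladium catalyst ionises only the allyl ester and morpholine traps the π-allyl fragment, should leave the angelate and the C11 silyl ether (a poor leaving group) untouched.

Step 15
Reactants: 29 (1E,6S,10S)-6-[(tert-butyldimethylsilyl)oxy]-8,8-dimethyl-10-{[(2Z)-2-methylbut-2-enoyl]oxy}-5-methylidenecycloundec-1-ene-1-carboxylic acid
Product: 30 (1E,6S,10S)-6-hydroxy-8,8-dimethyl-10-{[(2Z)-2-methylbut-2-enoyl]oxy}-5-methylidenecycloundec-1-ene-1-carboxylic acid (CNP0263820.1)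
Conditions: HF·pyridine, THF/pyridine, 0 °C → rt
Reagents that add atoms: none
Why: fluoride cleavage of the secondary silyl ether under buffered, weakly acidic conditions should free C11–OH without acyl migration, without Z→E isomerisation of the angelate and without lactonisation, because C7–O is acylated.

Compound list
1 | 2-methylpropene | CC(C)=C | starting material
2 | (−)-B-chlorodiisopinocampheylborane, chlorobis[(1R,2S,3R,5R)-2,6,6-trimethylbicyclo[3.1.1]hept-3-yl]borane | ClB([C@H]1[C@H](C)[C@H]2C[C@@H](C1)C2(C)C)[C@H]1[C@H](C)[C@H]2C[C@@H](C1)C2(C)C | starting material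
3 | 2-methylenepropane-1,3-diyldilithium (TMEDA complex) | [Li]CC(=C)C[Li] | intermediate
4 | 2-methylenepropane-1,3-diylbis(diisopinocampheylborane) | C=C(CB([C@H]1[C@H](C)[C@H]2C[C@@H](C1)C2(C)C)[C@H]1[C@H](C)[C@H]2C[C@@H](C1)C2(C)C)CB([C@H]1[C@H](C)[C@H]2C[C@@H](C1)C2(C)C)[C@H]1[C@H](C)[C@H]2C[C@@H](C1)C2(C)C | intermediate
5 | methyl 4-oxobutanoate | COC(=O)CCC=O | starting material
6 | 3-(trimethylsilyl)prop-2-ynal | C[Si](C)(C)C#CC=O | starting material
7 | methyl (4R)-4-[(diisopinocampheylboryl)oxy]-6-[(diisopinocampheylboryl)methyl]hept-6-enoate | COC(=O)CC[C@@H](OB([C@H]1[C@H](C)[C@H]2C[C@@H](C1)C2(C)C)[C@H]1[C@H](C)[C@H]2C[C@@H](C1)C2(C)C)CC(=C)CB([C@H]1[C@H](C)[C@H]2C[C@@H](C1)C2(C)C)[C@H]1[C@H](C)[C@H]2C[C@@H](C1)C2(C)C | intermediate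
8 | methyl (4R,8S)-4,8-bis[(diisopinocampheylboryl)oxy]-6-methylidene-10-(trimethylsilyl)dec-9-ynoate | COC(=O)CC[C@@H](OB([C@H]1[C@H](C)[C@H]2C[C@@H](C1)C2(C)C)[C@H]1[C@H](C)[C@H]2C[C@@H](C1)C2(C)C)CC(=C)C[C@H](OB([C@H]1[C@H](C)[C@H]2C[C@@H](C1)C2(C)C)[C@H]1[C@H](C)[C@H]2C[C@@H](C1)C2(C)C)C#C[Si](C)(C)C | intermediate
9 | methyl (4R,8S)-4,8-dihydroxy-6-methylidene-10-(trimethylsilyl)dec-9-ynoate | COC(=O)CC[C@@H](O)CC(=C)C[C@H](O)C#C[Si](C)(C)C | intermediate
10 | (5R)-5-[(4S)-4-hydroxy-2-methylidene-6-(trimethylsilyl)hex-5-yn-1-yl]oxolan-2-one | O=C1CC[C@@H](O1)CC(=C)C[C@H](O)C#C[Si](C)(C)C | intermediate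
11 | (5R)-5-{(4S)-4-[(tert-butyldimethylsilyl)oxy]-2-methylidene-6-(trimethylsilyl)hex-5-yn-1-yl}oxolan-2-one | O=C1CC[C@@H](O1)CC(=C)C[C@H](O[Si](C)(C)C(C)(C)C)C#C[Si](C)(C)C | intermediate
12 | N′-alkyl octane-1-sulfonohydrazide in which C9 of 11 carries CH3 and CH2NHNHSO2C8H17 (C9 epimers) | O=C1CC[C@@H](O1)CC(C)(CNNS(=O)(=O)CCCCCCCC)C[C@H](O[Si](C)(C)C(C)(C)C)C#C[Si](C)(C)C | intermediate
13 | (5R)-5-{(4S)-4-[(tert-butyldimethylsilyl)oxy]-2,2-dimethyl-6-(trimethylsilyl)hex-5-yn-1-yl}oxolan-2-one | O=C1CC[C@@H](O1)CC(C)(C)C[C@H](O[Si](C)(C)C(C)(C)C)C#C[Si](C)(C)C | intermediate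
14 | (5R)-5-{(4S)-4-[(tert-butyldimethylsilyl)oxy]-2,2-dimethylhex-5-yn-1-yl}oxolan-2-one | O=C1CC[C@@H](O1)CC(C)(C)C[C@H](O[Si](C)(C)C(C)(C)C)C#C | intermediate
15 | (Z)-2-iodoalkenyl-9-BBN adduct of 14 (boron on the terminal carbon, iodine on C1, cis) | O=C1CC[C@@H](O1)CC(C)(C)C[C@H](O[Si](C)(C)C(C)(C)C)/C(I)=C/B1C2CCCC1CCC2 | intermediate
16 | (5R)-5-{(4S)-4-[(tert-butyldimethylsilyl)oxy]-5-iodo-2,2-dimethylhex-5-en-1-yl}oxolan-2-one | O=C1CC[C@@H](O1)CC(C)(C)C[C@H](O[Si](C)(C)C(C)(C)C)C(I)=C | intermediate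
17 | 3,3-diethoxyprop-1-ene (acrolein diethyl acetal) | C=CC(OCC)OCC | starting material
18 | B-(3,3-diethoxypropyl)-9-borabicyclo[3.3.1]nonane | CCOC(CCB1C2CCCC1CCC2)OCC | intermediate
19 | (5R)-5-{(4S)-4-[(tert-butyldimethylsilyl)oxy]-8,8-diethoxy-2,2-dimethyl-5-methylideneoctyl}oxolan-2-one | O=C1CC[C@@H](O1)CC(C)(C)C[C@H](O[Si](C)(C)C(C)(C)C)C(=C)CCC(OCC)OCC | intermediate
20 | diethyl (5R)-5-{(4S)-4-[(tert-butyldimethylsilyl)oxy]-8,8-diethoxy-2,2-dimethyl-5-methylideneoctyl}-4,5-dihydrofuran-2-yl phosphate | CCOP(=O)(OCC)OC1=CC[C@@H](O1)CC(C)(C)C[C@H](O[Si](C)(C)C(C)(C)C)C(=C)CCC(OCC)OCC | intermediate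
21 | diethyl [(5S)-5-{(4S)-4-[(tert-butyldimethylsilyl)oxy]-8,8-diethoxy-2,2-dimethyl-5-methylideneoctyl}-2-oxooxolan-3-yl]phosphonate (C3 epimers) | O=C1C(P(=O)(OCC)OCC)C[C@@H](O1)CC(C)(C)C[C@H](O[Si](C)(C)C(C)(C)C)C(=C)CCC(OCC)OCC | intermediate
22 | diethyl [(5S)-5-{(4S)-4-[(tert-butyldimethylsilyl)oxy]-2,2-dimethyl-5-methylidene-8-oxooctyl}-2-oxooxolan-3-yl]phosphonate (C3 epimers) | O=C1C(P(=O)(OCC)OCC)C[C@@H](O1)CC(C)(C)C[C@H](O[Si](C)(C)C(C)(C)C)C(=C)CCC=O | intermediate
23 | (1E,6S,10S)-6-[(tert-butyldimethylsilyl)oxy]-8,8-dimethyl-5-methylidene-11-oxabicyclo[8.2.1]tridec-1-en-12-one | C=C1CC/C=C2/C(=O)O[C@H](C2)CC(C)(C)C[C@@H]1O[Si](C)(C)C(C)(C)C | intermediate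
24 | potassium (1E,6S,10S)-6-[(tert-butyldimethylsilyl)oxy]-10-hydroxy-8,8-dimethyl-5-methylidenecycloundec-1-ene-1-carboxylate | C=C1CC/C=C(/C(=O)[O-])C[C@@H](O)CC(C)(C)C[C@@H]1O[Si](C)(C)C(C)(C)C.[K+] | intermediate
25 | prop-2-en-1-yl (1E,6S,10S)-6-[(tert-butyldimethylsilyl)oxy]-10-hydroxy-8,8-dimethyl-5-methylidenecycloundec-1-ene-1-carboxylate | C=C1CC/C=C(/C(=O)OCC=C)C[C@@H](O)CC(C)(C)C[C@@H]1O[Si](C)(C)C(C)(C)C | intermediate
26 | angelic acid, (2Z)-2-methylbut-2-enoic acid | C/C=C(/C)C(=O)O | starting material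
27 | (2Z)-2-methylbut-2-enoic 2,4,6-trichlorobenzoic anhydride | C/C=C(/C)C(=O)OC(=O)c1c(Cl)cc(Cl)cc1Cl | intermediate
28 | prop-2-en-1-yl (1E,6S,10S)-6-[(tert-butyldimethylsilyl)oxy]-8,8-dimethyl-10-{[(2Z)-2-methylbut-2-enoyl]oxy}-5-methylidenecycloundec-1-ene-1-carboxylate | C=C1CC/C=C(/C(=O)OCC=C)C[C@@H](OC(=O)/C(C)=C\C)CC(C)(C)C[C@@H]1O[Si](C)(C)C(C)(C)C | intermediate
29 | (1E,6S,10S)-6-[(tert-butyldimethylsilyl)oxy]-8,8-dimethyl-10-{[(2Z)-2-methylbut-2-enoyl]oxy}-5-methylidenecycloundec-1-ene-1-carboxylic acid | C=C1CC/C=C(/C(=O)O)C[C@@H](OC(=O)/C(C)=C\C)CC(C)(C)C[C@@H]1O[Si](C)(C)C(C)(C)C | intermediate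
30 | (1E,6S,10S)-6-hydroxy-8,8-dimethyl-10-{[(2Z)-2-methylbut-2-enoyl]oxy}-5-methylidenecycloundec-1-ene-1-carboxylic acid | C=C1CC/C=C(/C(=O)O)C[C@@H](OC(=O)/C(C)=C\C)CC(C)(C)C[C@@H]1O | target

Total step count: 15.
Longest linear sequence: 15 steps (1 and 2 to 30); 5, 6, 17 and 26 enter as purchased materials.

Steps most likely to fail

1. Step 2 (proposed new method). The process at risk is statistical scrambling: a second molecule of aldehyde 5 may add to mono-adduct 7 before the ynal arrives, and linchpin left untouched by 5 then takes up two molecules of 6. Incomplete dimetalation in step 1 would add a monoborane that simply methallylates the aldehydes. Fallback with known chemistry, setting out from 5 and coming back at 10: the two bonds are made one at a time with a silicon/tin linchpin. Commercial 2-(chloromethyl)allyltrimethylsilane and Bu3SnLi give tributyl{2-[(trimethylsilyl)methyl]prop-2-en-1-yl}stannane F1. Catalytic asymmetric Keck allylation of 5 with F1 ((S)-BINOL, Ti(OiPr)4, 4 Å molecular sieves, CH2Cl2, −20 °C; the BINOL antipode is the one expected to deliver the allyl unit to the Si face) should react only at the stannane terminus and give methyl (4R)-4-hydroxy-6-[(trimethylsilyl)methyl]hept-6-enoate F2. PPTS then closes this to (5R)-5-{2-[(trimethylsilyl)methyl]prop-2-en-1-yl}oxolan-2-one F3. Hosomi–Sakurai addition of F3 to 6 (BF3·OEt2, CH2Cl2, −78 °C) forms C10–C11 without stereocontrol and gives (5R)-5-[4-hydroxy-2-methylidene-6-(trimethylsilyl)hex-5-yn-1-yl]oxolan-2-one F4 as a mixture of C11 epimers. Dess–Martin oxidation gives the ynone (5R)-5-[2-methylidene-4-oxo-6-(trimethylsilyl)hex-5-yn-1-yl]oxolan-2-one F5, and Noyori transfer hydrogenation (RuCl[(S,S)-TsDPEN](p-cymene), iPrOH, rt; catalyst antipode chosen for the (S)-carbinol) resets C11 to give 10.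

2. Step 11. The process at risk is intermolecular olefination (oligomer formation) outrunning closure of the strained medium ring, together with erosion of alkene geometry. Fallback, setting out from 19 and coming back at 23: the ring is closed by a reductive aldol instead of an olefination. The lactone enolate of 19 (LiN(SiMe3)2, Me3SiCl, THF, −78 °C) is brominated with NBS to give the α-bromo lactone F6 (the 3-bromo analogue of 19, C3 epimers). PPTS in acetone/H2O frees the aldehyde, giving the α-bromo lactone aldehyde F7. SmI2 (THF, −78 °C, high dilution) then effects an intramolecular Reformatsky-type addition of the samarium enolate to the aldehyde, a closure known to tolerate medium rings, and gives the bicyclic β-hydroxy lactone F8 (C4 carbinol, C4/C5 diastereomers). MsCl/Et3N converts it into the methanesulfonate F9, and DBU eliminates to the conjugated (E)-alkylidene lactone 23.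

3. Step 13. The process at risk is relactonisation of the γ-hydroxy ester (attack of C7–OH on the allyl ester with loss of allyl alcohol) and Z→E drift of the angelate under warm basic conditions, both competing with a slow acylation. Fallback, setting out from 23 and coming back at 29: the carboxyl carbon is taken out of the acyl oxidation state while C7–OH is acylated. iBu2AlH (CH2Cl2, −78 → 0 °C) reduces the lactone of 23 to the diol F10 (C5–CH2OH and C7–OH free, (E)-alkene and C11 silyl ether unchanged). TESCl/imidazole at −20 °C silylates the primary allylic hydroxyl selectively to give the primary triethylsilyl ether F11. The same mixed-anhydride angeloylation, now with no ester to close onto, gives the C7 angelate F12. PPTS in MeOH at 0 °C removes only the primary triethylsilyl group, giving the primary allylic alcohol F13. MnO2 (CH2Cl2) gives the enal F14, and Pinnick oxidation (NaClO2, NaH2PO4, 2-methylbut-2-ene, tBuOH/H2O) gives acid 29.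

Further compounds
F1 | step 2 | tributyl{2-[(trimethylsilyl)methyl]prop-2-en-1-yl}stannane | CCCC[Sn](CCCC)(CCCC)CC(=C)C[Si](C)(C)C
F2 | step 2 | methyl (4R)-4-hydroxy-6-[(trimethylsilyl)methyl]hept-6-enoate | COC(=O)CC[C@@H](O)CC(=C)C[Si](C)(C)C
F3 | step 2 | (5R)-5-{2-[(trimethylsilyl)methyl]prop-2-en-1-yl}oxolan-2-one | O=C1CC[C@@H](O1)CC(=C)C[Si](C)(C)C
F4 | step 2 | (5R)-5-[4-hydroxy-2-methylidene-6-(trimethylsilyl)hex-5-yn-1-yl]oxolan-2-one, C11 epimer mixture | O=C1CC[C@@H](O1)CC(=C)CC(O)C#C[Si](C)(C)C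
F5 | step 2 | (5R)-5-[2-methylidene-4-oxo-6-(trimethylsilyl)hex-5-yn-1-yl]oxolan-2-one | O=C1CC[C@@H](O1)CC(=C)CC(=O)C#C[Si](C)(C)C
F6 | step 11 | 3-bromo analogue of 19 (α-bromo lactone, C3 epimers) | O=C1C(Br)C[C@@H](O1)CC(C)(C)C[C@H](O[Si](C)(C)C(C)(C)C)C(=C)CCC(OCC)OCC
F7 | step 11 | α-bromo lactone aldehyde (acetal of F6 hydrolysed) | O=C1C(Br)C[C@@H](O1)CC(C)(C)C[C@H](O[Si](C)(C)C(C)(C)C)C(=C)CCC=O
F8 | step 11 | bicyclic β-hydroxy lactone (C4–OH, C4/C5 diastereomers) | C=C1CCC(O)C2C[C@@H](OC2=O)CC(C)(C)C[C@@H]1O[Si](C)(C)C(C)(C)C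
F9 | step 11 | methanesulfonate of F8 | C=C1CCC(OS(C)(=O)=O)C2C[C@@H](OC2=O)CC(C)(C)C[C@@H]1O[Si](C)(C)C(C)(C)C
F10 | step 13 | diol from reduction of 23 (C5–CH2OH, C7–OH, C11–OTBS, (E)-alkene) | C=C1CC/C=C(/CO)C[C@@H](O)CC(C)(C)C[C@@H]1O[Si](C)(C)C(C)(C)C
F11 | step 13 | primary triethylsilyl ether of F10 | C=C1CC/C=C(/CO[Si](CC)(CC)CC)C[C@@H](O)CC(C)(C)C[C@@H]1O[Si](C)(C)C(C)(C)C
F12 | step 13 | C7 angelate of F11 | C=C1CC/C=C(/CO[Si](CC)(CC)CC)C[C@@H](OC(=O)/C(C)=C\C)CC(C)(C)C[C@@H]1O[Si](C)(C)C(C)(C)C
F13 | step 13 | primary allylic alcohol from F12 | C=C1CC/C=C(/CO)C[C@@H](OC(=O)/C(C)=C\C)CC(C)(C)C[C@@H]1O[Si](C)(C)C(C)(C)C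
F14 | step 13 | enal from F13 | C=C1CC/C=C(/C=O)C[C@@H](OC(=O)/C(C)=C\C)CC(C)(C)C[C@@H]1O[Si](C)(C)C(C)(C)C
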